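If substrate, target and isomer of the product turn into one another around a closed loop, two of whose steps run on one catalyst, the question for each vessel is how many relaxations fit into the time it gives.

    target + catalyst ⇌ isomer of the product + catalyst, rate k1*[catalyst]*[target] forward; the back reaction follows from the equilibrium constant (K1 = 0.067, k1 = 11000 M⁻¹ s⁻¹)
    isomer of the product ⇌ substrate (k2 = 0.75 s⁻¹)
    substrate + catalyst ⇌ target + catalyst, rate k3*[substrate]*[catalyst] forward; the back reaction follows from the equilibrium constant (K3 = 1.6, k3 = 29000 M⁻¹ s⁻¹)

| setting | Saturday's | Monday's | Wednesday's |
|---|---|---|---|
| substrate | 0.050 M | 0.050 M | 0.050 M (fed, over 25.0 s) |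
| catalyst | 0.10 mM | 0.10 mM | 0.10 mM |
| remark | one stirred flow tank at steady state, fed with the mixture as stated, mean residence time 50 s | everything together in a closed stirred flask, run for 50 s | all but substrate at the start; substrate goes in evenly over 25.0 s, the run ends at 50 s |
| time |  | 50 s | 50 s |

* the set-up with the highest amount of target at the outlet or at the end, in percent of the substrate put in ("none" if the first two lie within 2 percentage points) (Saturday's / Monday's / Wednesday's / none)
* amount of target at the outlet or at the end, in percent of the substrate put in, Saturday's
* amount of target at the outlet or at the end, in percent of the substrate put in, Monday's
* amount of target at the outlet or at the end, in percent of the substrate put in, Wednesday's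

- the stated concentrations are those of everything mixed, before any reaction; amounts are the same in each set-up
- the feed brings no volume worth counting
- run time (Monday's): 50 s

**Where does the loop come to rest?** Write K = 1.6 for target over substrate and L = 0.067 for isomer of the product over target. The third constant is the inverse of their product, so the loop closes without net circulation. Substrate, target and isomer of the product then stand as one to K to KL, and the target share is y_eq = K/(1 + K + KL) = 59.1 %.

**Which rate do you compare?** Let k = 29000 M⁻¹ s⁻¹ and c = 0.10 mM. Catalyst is not consumed, so the substrate–target step is pseudo-first-order, with relaxation rate λ = kc + kc/K = 4.71 s⁻¹. Against a residence or run time τ = 50 s, λτ = 236, and this N, the number of relaxations fitting into the time given, is the balance number.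

**Does that comparison drift as the flask fills?** No: every step is first order in the organic species, and λ holds no concentration of them.

**Where is the weak spot?** λ counts one step of the three. The target–isomer pair relaxes at 17.5 s⁻¹, faster than λ. The uncatalysed step, with forward rate constant 0.75 s⁻¹, is slower than λ but still outruns the washout, so I leave both out of N.

**And the vessels?** Saturday's tank gives y_eq·N/(1 + N) = 58.9 %. In Monday's flask the remainder falls as exp(−N), which leaves 59.1 %. In Wednesday's flask the last substrate still has 25.0 s, a balance number of 118, so it also gives 59.1 %. The gap of 0.20 percentage points lies inside the margin, so I call the set-ups tied.

The forecast gave 58.9 %, 59.1 % and 59.1 %, best none, holding that “the set-ups are effectively tied”.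

The simulation gives 58.9 % for Saturday's, 59.1 % for Monday's and 59.1 % for Wednesday's, best none. In Wednesday's flask the relaxation half-life of substrate and target by their step, both ways together, is 0.147 s, shorter than the 25.0 s after the feed, and Monday's 59.1 % taken through N/(1 + N) gives 58.9 % for Saturday's tank. The neighbour of Wednesday's flask charged with 2.5 × 10⁻⁴ M of catalyst has its balance number over that tail multiplied by 2.50, to 295, and ends at 59.1 % target.

The numbers come from no measurement; the result is computed.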